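## Retrosynthetic overview

1. Target 26 ⇐ 25 by E1cB unveiling of the exocyclic methylene; 25 ⇐ 24 by ring-closing metathesis at C1=C10 (ten-membered carbocycle, formed second).
2. 24 ⇐ ketone 23 (CBS reduction sets C8) ⇐ dithiane 22. Key C7–C8 bond: conjugate addition of lithiated dithiane 19 (C8 acyl-anion equivalent) to butenolide 12, anti to the C6 side chain, with the enolate trapped by CH2O (C13).
3. 12 (γ-lactone, formed first) ⇐ Lindlar reduction/lactonization of ynoate 10 ⇐ asymmetric alkynylation of enal 7 with methyl propiolate (sets C6).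
4. 7 ⇐ (E)-selective cross-aldol condensation of hex-5-enal with glyoxal mono(dimethyl acetal), which fixes the C4=C5 geometry; 18 ⇐ 1,3-dithiane + 3-chloro-2-(chloromethyl)prop-1-ene.

Assumption: atom labels C1–C15 are the germacranolide labels of the target (lactone C6–C7–C11–C12, C13 = exocyclic methylene, C8 = carbinol, C14 on C10, C15 on C4), and (S,S)-ProPhenol is taken to give Si-face alkynylation of 7 (otherwise its mirror-image ligand is used).

## Route

Step 1
Reactants: 1 hex-5-enal; 2 2,2-dimethoxyacetaldehyde (60% aqueous solution)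
Product: 4 (2E)-2-(but-3-en-1-yl)-4,4-dimethoxybut-2-enal, via aldol adduct 3 (not isolated)
Conditions: pyrrolidine (20 mol %), PhCO2H (20 mol %), toluene, 60 °C, slow addition of 1 to 2 (1.5 equiv)
Reagents that add atoms: none
Why: Amine-catalysed cross-aldol condensation in which only 1 forms the enamine; dehydration gives the thermodynamic (E)-2-alkylenal (CHO trans to the acetal carbon), which fixes the later C4=C5 geometry (C3 cis to C6).

Step 2
Reactants: 4
Product: 6 (2E)-2-(but-3-en-1-yl)-4,4-dimethoxybut-2-en-1-yl acetate, via aluminium alkoxide 5 (not isolated)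
Conditions: i-Bu2AlH, CH2Cl2, −78 °C; then Ac2O, pyridine, DMAP, −78 °C to rt
Reagents that add atoms: acetic anhydride CC(=O)OC(C)=O
Why: 1,2-Reduction of the enal with in situ acetylation of the aluminium alkoxide (reductive acetylation) installs the C15 acetate and leaves the acetal untouched.

Step 3
Reactants: 6
Product: 7 (2E)-2-(but-3-en-1-yl)-4-oxobut-2-en-1-yl acetate
Conditions: Amberlyst-15, THF–H2O (10:1), 0 °C to rt
Reagents that add atoms: water O
Why: Mild acid-catalysed hydrolysis of the vinylogous acetal releases the C6 aldehyde under conditions that spare the allylic acetate and the alkene geometry.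

Step 4
Reactants: 7; 8 methyl propiolate
Product: 10 methyl (4R,5E)-6-(acetoxymethyl)-4-hydroxydeca-5,9-dien-2-ynoate, via alkynylzinc 9 (not isolated)
Conditions: (S,S)-ProPhenol (20 mol %), Me2Zn (3 equiv), Ph3PO (40 mol %), toluene, 0 °C; aq. NH4Cl
Reagents that add atoms: none
Why: Zinc–ProPhenol-catalysed asymmetric alkynylation of an enal, in which the dinuclear zinc catalyst delivers the alkynyl group to the Si face of the aldehyde and so sets C6 (R).

Step 5
Reactants: 10
Product: 12 (5S)-5-[(1E)-2-(acetoxymethyl)hexa-1,5-dien-1-yl]furan-2(5H)-one, via (Z)-hydroxy enoate 11 (not isolated)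
Conditions: H2 (1 atm), Pd on CaCO3 poisoned with Pb(OAc)2, quinoline, EtOAc, rt; then PPTS (cat.), CH2Cl2, rt
Reagents that add atoms: none
Why: Lindlar cis-semihydrogenation of the ynoate and lactonization of the (Z)-γ-hydroxy enoate close the γ-lactone without touching C6 (the descriptor becomes S only through a change in CIP priorities).

Step 6
Reactants: 13 1,3-dithiane; 14 3-chloro-2-(chloromethyl)prop-1-ene
Product: 16 2-[2-(chloromethyl)prop-2-en-1-yl]-1,3-dithiane, via 2-lithio-1,3-dithiane 15 (not isolated)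
Conditions: n-BuLi, THF, −30 °C; then cannulated into 14 (3 equiv), THF, −78 °C to 0 °C
Reagents that add atoms: none
Why: Corey–Seebach alkylation of the dithiane anion, kept at monoalkylation by inverse addition to excess dichloride.

Step 7
Reactants: 16
Product: 18 2-(1,3-dithian-2-ylmethyl)prop-2-en-1-ol, via allylic acetate 17 (not isolated)
Conditions: KOAc, DMF, 60 °C; then K2CO3 (cat.), MeOH, rt
Reagents that add atoms: potassium acetate CC(=O)[O-].[K+]
Why: SN2 displacement of the allylic chloride by acetate and in situ methanolysis give the allylic alcohol that becomes C14–OH.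

Step 8
Reactants: 18; 12
Product: 21 (3R,4S,5R)-5-[(1E)-2-(acetoxymethyl)hexa-1,5-dien-1-yl]-3-(hydroxymethyl)-4-{2-[2-(hydroxymethyl)prop-2-en-1-yl]-1,3-dithian-2-yl}dihydrofuran-2(3H)-one, via dilithio dithiane 19 (not isolated), via lithium enolate 20 (not isolated)
Conditions: 18, n-BuLi (2.1 equiv), THF, −78 to −25 °C; DMPU, −78 °C, then 12; monomeric CH2O (gas, from cracking paraformaldehyde), −78 to −40 °C; AcOH, −78 °C
Reagents that add atoms: formaldehyde C=O
Why: Corey–Seebach acyl-anion conjugate addition to the butenolide with aldol trapping of the lactone enolate (tandem Michael–aldol), in which the C8 carbanion attacks C7 anti to the C6 alkenyl group (C7 set trans to C6) and CH2O enters anti to the new C7 substituent (C11, removed in step 13).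

Step 9
Reactants: 21
Product: 22 (3R,4S,5R)-5-[(1E)-2-(acetoxymethyl)hexa-1,5-dien-1-yl]-3-[(2-methylpropanoyloxy)methyl]-4-(2-{2-[(2-methylpropanoyloxy)methyl]prop-2-en-1-yl}-1,3-dithian-2-yl)dihydrofuran-2(3H)-one
Conditions: (i-PrCO)2O, pyridine, DMAP (cat.), CH2Cl2, 0 °C
Reagents that add atoms: 2-methylpropanoic anhydride CC(C)C(=O)OC(=O)C(C)C
Why: Acylation of both primary alcohols, the C14 isobutyrate being the ester of the target and the C13 isobutyrate the leaving group for the final elimination.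

Step 10
Reactants: 22
Product: 23 (3R,4S,5R)-5-[(1E)-2-(acetoxymethyl)hexa-1,5-dien-1-yl]-3-[(2-methylpropanoyloxy)methyl]-4-{3-[(2-methylpropanoyloxy)methyl]but-3-enoyl}dihydrofuran-2(3H)-one
Conditions: PhI(OCOCF3)2 (1.5 equiv), MeCN–H2O (9:1), 0 °C, 10 min; aq. NaHCO3 work-up; used at once
Reagents that add atoms: water O
Why: Oxidative dithiane hydrolysis with a hypervalent iodine reagent unmasks the C8 ketone under cold, base-free conditions, so the β,γ-unsaturated ketone and the β-acyloxy lactone survive.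

Step 11
Reactants: 23
Product: 24 (3R,4R,5R)-5-[(1E)-2-(acetoxymethyl)hexa-1,5-dien-1-yl]-4-{(1R)-1-hydroxy-3-[(2-methylpropanoyloxy)methyl]but-3-en-1-yl}-3-[(2-methylpropanoyloxy)methyl]dihydrofuran-2(3H)-one
Conditions: (S)-2-methyl-CBS-oxazaborolidine (20 mol %), catecholborane (1.5 equiv), toluene, −78 °C; pH 7 buffer
Reagents that add atoms: none
Why: Corey–Bakshi–Shibata reduction, in which the catalyst distinguishes the branched C7 side (large) from the C9 methylene (small) and delivers hydride to give the (8R)-alcohol by reagent control.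

Step 12
Reactants: 24
Product: 25 (3R,3aR,4R,6E,10E,11aR)-10-(acetoxymethyl)-4-hydroxy-3,6-bis[(2-methylpropanoyloxy)methyl]-3a,4,5,8,9,11a-hexahydrocyclodeca[b]furan-2(3H)-one
Conditions: second-generation Grubbs catalyst (15 mol %), toluene (1 mM), 80 °C
Reagents that add atoms: none
Why: Ring-closing metathesis of the terminal vinyl group with the 1,1-disubstituted alkene forms the ten-membered ring, the ring constraint favouring the C1=C10 alkene with C2 and C9 cis (E by CIP), while the still-masked exocyclic methylene cannot compete.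

Step 13
Reactants: 25
Product: 26 CNP0312458.1, (3aR,4R,6E,10E,11aR)-10-(acetoxymethyl)-4-hydroxy-3-methylidene-6-[(2-methylpropanoyloxy)methyl]-3a,4,5,8,9,11a-hexahydrocyclodeca[b]furan-2(3H)-one
Conditions: DBU (1.2 equiv), CH2Cl2, 0 °C, 30 min
Reagents that add atoms: none
Why: E1cB β-elimination of 2-methylpropanoic acid from the α-(acyloxymethyl) lactone unveils the α-methylene-γ-butyrolactone, removing the C11 stereocentre and leaving C6, C7 and C8 (all R) untouched.

## Compound list

1 | hex-5-enal | C=CCCCC=O | starting material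
2 | 2,2-dimethoxyacetaldehyde | COC(OC)C=O | starting material
3 | 2-(but-3-en-1-yl)-3-hydroxy-4,4-dimethoxybutanal (aldol adduct, diastereomer mixture) | C=CCCC(C=O)C(O)C(OC)OC | intermediate
4 | (2E)-2-(but-3-en-1-yl)-4,4-dimethoxybut-2-enal | O=C/C(CCC=C)=C/C(OC)OC | intermediate
5 | diisobutylaluminium (2E)-2-(but-3-en-1-yl)-4,4-dimethoxybut-2-en-1-olate | CC(C)C[Al](CC(C)C)OC/C(CCC=C)=C/C(OC)OC | intermediate
6 | (2E)-2-(but-3-en-1-yl)-4,4-dimethoxybut-2-en-1-yl acetate | CC(=O)OC/C(CCC=C)=C/C(OC)OC | intermediate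
7 | (2E)-2-(but-3-en-1-yl)-4-oxobut-2-en-1-yl acetate | CC(=O)OC/C(CCC=C)=C/C=O | intermediate
8 | methyl propiolate | C#CC(=O)OC | starting material
9 | methyl 3-(methylzincio)prop-2-ynoate | C[Zn]C#CC(=O)OC | intermediate
10 | methyl (4R,5E)-6-(acetoxymethyl)-4-hydroxydeca-5,9-dien-2-ynoate | O[C@@H](C#CC(=O)OC)/C=C(/COC(C)=O)CCC=C | intermediate
11 | methyl (2Z,4S,5E)-6-(acetoxymethyl)-4-hydroxydeca-2,5,9-trienoate | O[C@@H](/C=C\C(=O)OC)/C=C(/COC(C)=O)CCC=C | intermediate
12 | (5S)-5-[(1E)-2-(acetoxymethyl)hexa-1,5-dien-1-yl]furan-2(5H)-one | O=C1O[C@H](/C=C(/COC(C)=O)CCC=C)C=C1 | intermediate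
13 | 1,3-dithiane | C1CSCSC1 | starting material
14 | 3-chloro-2-(chloromethyl)prop-1-ene | C=C(CCl)CCl | starting material
15 | 2-lithio-1,3-dithiane | [Li]C1SCCCS1 | intermediate
16 | 2-[2-(chloromethyl)prop-2-en-1-yl]-1,3-dithiane | C=C(CCl)CC1SCCCS1 | intermediate
17 | 2-(1,3-dithian-2-ylmethyl)prop-2-en-1-yl acetate | CC(=O)OCC(=C)CC1SCCCS1 | intermediate
18 | 2-(1,3-dithian-2-ylmethyl)prop-2-en-1-ol | OCC(=C)CC1SCCCS1 | intermediate
19 | O,C2-dilithio derivative of 18 | [Li]OCC(=C)CC1([Li])SCCCS1 | intermediate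
20 | lithium lactone enolate of the conjugate adduct (C14 as lithium alkoxide) | [Li]OC=1O[C@H](/C=C(/COC(C)=O)CCC=C)[C@@H](C2(CC(=C)CO[Li])SCCCS2)C=1 | intermediate
21 | (3R,4S,5R)-5-[(1E)-2-(acetoxymethyl)hexa-1,5-dien-1-yl]-3-(hydroxymethyl)-4-{2-[2-(hydroxymethyl)prop-2-en-1-yl]-1,3-dithian-2-yl}dihydrofuran-2(3H)-one | O=C1O[C@H](/C=C(/COC(C)=O)CCC=C)[C@@H](C2(CC(=C)CO)SCCCS2)[C@@H]1CO | intermediate
22 | (3R,4S,5R)-5-[(1E)-2-(acetoxymethyl)hexa-1,5-dien-1-yl]-3-[(2-methylpropanoyloxy)methyl]-4-(2-{2-[(2-methylpropanoyloxy)methyl]prop-2-en-1-yl}-1,3-dithian-2-yl)dihydrofuran-2(3H)-one | O=C1O[C@H](/C=C(/COC(C)=O)CCC=C)[C@@H](C2(CC(=C)COC(=O)C(C)C)SCCCS2)[C@@H]1COC(=O)C(C)C | intermediate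
23 | (3R,4S,5R)-5-[(1E)-2-(acetoxymethyl)hexa-1,5-dien-1-yl]-3-[(2-methylpropanoyloxy)methyl]-4-{3-[(2-methylpropanoyloxy)methyl]but-3-enoyl}dihydrofuran-2(3H)-one | O=C1O[C@H](/C=C(/COC(C)=O)CCC=C)[C@@H](C(=O)CC(=C)COC(=O)C(C)C)[C@@H]1COC(=O)C(C)C | intermediate
24 | (3R,4R,5R)-5-[(1E)-2-(acetoxymethyl)hexa-1,5-dien-1-yl]-4-{(1R)-1-hydroxy-3-[(2-methylpropanoyloxy)methyl]but-3-en-1-yl}-3-[(2-methylpropanoyloxy)methyl]dihydrofuran-2(3H)-one | O=C1O[C@H](/C=C(/COC(C)=O)CCC=C)[C@@H]([C@H](O)CC(=C)COC(=O)C(C)C)[C@@H]1COC(=O)C(C)C | intermediate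
25 | (3R,3aR,4R,6E,10E,11aR)-10-(acetoxymethyl)-4-hydroxy-3,6-bis[(2-methylpropanoyloxy)methyl]-3a,4,5,8,9,11a-hexahydrocyclodeca[b]furan-2(3H)-one | CC(C)C(=O)OC[C@@H]1C(=O)O[C@@H]2/C=C(/COC(C)=O)CC/C=C(/COC(=O)C(C)C)C[C@@H](O)[C@@H]12 | intermediate
26 | CNP0312458.1, (3aR,4R,6E,10E,11aR)-10-(acetoxymethyl)-4-hydroxy-3-methylidene-6-[(2-methylpropanoyloxy)methyl]-3a,4,5,8,9,11a-hexahydrocyclodeca[b]furan-2(3H)-one | C=C1C(=O)O[C@@H]2/C=C(/COC(C)=O)CC/C=C(/COC(=O)C(C)C)C[C@@H](O)[C@@H]12 | target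

## Step count and risks

Total steps: 13. Longest linear sequence: 11 (steps 1–5 and 8–13).

Steps most likely to fail:

**Step 8 (three-component coupling).** The strongly basic dithiane anion may deprotonate the acidic γ-position (C6–H) of 12 or attack the C15 acetate instead of adding to C7.

**Step 11 (CBS reduction).** Discrimination between a branched alkyl and an allylic methylene may give only a modest C8 ratio, and the ketone is sensitive. The fallback sets out from 23 and comes back at 24. Compound 23 is reduced without reagent control (NaBH4, CeCl3, MeOH, −78 °C) and the epimers are separated. The unwanted (3R,4R,5R)-5-[(1E)-2-(acetoxymethyl)hexa-1,5-dien-1-yl]-4-{(1S)-1-hydroxy-3-[(2-methylpropanoyloxy)methyl]but-3-en-1-yl}-3-[(2-methylpropanoyloxy)methyl]dihydrofuran-2(3H)-one F1 is inverted by Mitsunobu reaction (ClCH2CO2H, PPh3, DIAD) to the (8R)-chloroacetate of 24 F2, which thiourea (NaHCO3, EtOH) cleaves selectively to 24.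

**Step 12 (ring-closing metathesis).** Closure of a ten-membered ring through a trisubstituted alkene may stall at oligomers or give the wrong alkene geometry. The fallback sets out from 23 and comes back at 25, moving ring closure ahead of the reduction. Metathesis of ketone 23 (planar C8, no free hydroxyl; same catalyst, 1 mM) gives the macrocyclic C8 ketone (4-oxo analogue of 25) F3, and reduction of F3 ((S)-2-methyl-CBS-oxazaborolidine, catecholborane, or NaBH4/CeCl3 attacking the outer face of the ring) gives 25.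

## Further compounds

F1 | step 11 | (3R,4R,5R)-5-[(1E)-2-(acetoxymethyl)hexa-1,5-dien-1-yl]-4-{(1S)-1-hydroxy-3-[(2-methylpropanoyloxy)methyl]but-3-en-1-yl}-3-[(2-methylpropanoyloxy)methyl]dihydrofuran-2(3H)-one (C8 epimer of 24) | O=C1O[C@H](/C=C(/COC(C)=O)CCC=C)[C@@H]([C@@H](O)CC(=C)COC(=O)C(C)C)[C@@H]1COC(=O)C(C)C
F2 | step 11 | (8R)-chloroacetate of 24 (OC(O)CH2Cl in place of the C8 hydroxyl) | O=C1O[C@H](/C=C(/COC(C)=O)CCC=C)[C@@H]([C@H](OC(=O)CCl)CC(=C)COC(=O)C(C)C)[C@@H]1COC(=O)C(C)C
F3 | step 12 | macrocyclic C8 ketone, (3R,3aS,6E,10E,11aR)-4-oxo analogue of 25 | CC(C)C(=O)OC[C@@H]1C(=O)O[C@@H]2/C=C(/COC(C)=O)CC/C=C(/COC(=O)C(C)C)CC(=O)[C@@H]12
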